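**Retrosynthetic overview**

- Labels: ring A = 3-hydroxy-4-methoxyphenyl, ring B = 4-hydroxy-3-methoxyphenyl; C7/C7' are their benzylic CH2 carbons, C8/C8' the two stereocentres, C9/C9' the CH2O carbons. The strategy rests on the chain O–C9–C8–C8'–C9': C9' is a single oxygenated carbon four atoms from the oxygen on C9, so the two benzoyloxymethyl arms are a reduced trans-γ-butyrolactone whose carbonyl carbon C9' can come from CO.
- Target ⇒ (debenzylation, benzoylation) (2R,3R)-diol ⇒ (LiAlH4) (3R,4R)-trans-lactone, the only ring of the route, closed once and then opened.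
- Lactone ⇒ palladium-catalysed asymmetric cyclocarbonylation of an achiral (E)-allylic alcohol: the C8'–C9' and C9'–O bonds are formed and C8 and C8' are set together.
- Allylic alcohol ⇒ (i-Bu2AlH) E-enoate ⇒ Wittig olefination (C8=C8') of the ring B arylacetaldehyde with an α-(ring A benzyl) stabilised ylide. The ylide comes from O-benzylisovanillin via the benzyl bromide and Ph3P=CHCO2Et, the aldehyde from homovanillyl alcohol; the base-free ylide is preferred to a phosphonate carbanion because the aldehyde is enolisable.

Key step: step 7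

Assumption: the sense of induction of BICP [2,2'-bis(diphenylphosphino)-1,1'-bicyclopentyl] on a γ-benzyl allylic alcohol cannot be read from the γ-aryl cases, so the ligand is used in whichever antipode leads to the 3R,4R lactone; O-benzylisovanillin, Ph3P=CHCO2Et and homovanillyl alcohol are taken as catalogue chemicals.

**Route**

Step 1
Reactants: 1 3-(benzyloxy)-4-methoxybenzaldehyde
Product: 2 [3-(benzyloxy)-4-methoxyphenyl]methanol
Conditions: NaBH4, MeOH, 0 °C to rt
Reagents that add atoms: none
Why: Borohydride reduction of an aromatic aldehyde to the benzylic alcohol, to which the aryl ethers are inert.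

Step 2
Reactants: 2 [3-(benzyloxy)-4-methoxyphenyl]methanol
Product: 3 3-(benzyloxy)-4-methoxybenzyl bromide
Conditions: PBr3, Et2O, 0 °C
Reagents that add atoms: phosphorus tribromide BrP(Br)Br
Why: Substitution of an electron-rich benzylic alcohol by bromide through its phosphite ester should be fast at 0 °C, and the bromide is used at once without storage.

Step 3
Reactants: 3 3-(benzyloxy)-4-methoxybenzyl bromide; 4 ethyl (triphenylphosphoranylidene)acetate
Product: 6 ethyl 3-[3-(benzyloxy)-4-methoxyphenyl]-2-(triphenylphosphoranylidene)propanoate, via phosphonium bromide 5 (not isolated)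
Conditions: toluene, 80 °C; then aq. NaOH, CH2Cl2, rt
Reagents that add atoms: none
Why: C-Alkylation of a stabilised phosphorus ylide by a benzylic bromide gives the α-substituted phosphonium salt, whose remaining acidic α-proton is removed by aqueous NaOH to give the α-benzyl stabilised ylide (ylide alkylation, the usual entry to α-substituted Wittig reagents).

Step 4
Reactants: 7 2-(4-hydroxy-3-methoxyphenyl)ethanol
Product: 8 2-[4-(benzyloxy)-3-methoxyphenyl]ethanol
Conditions: BnBr, K2CO3, acetone, reflux
Reagents that add atoms: benzyl bromide BrCc1ccccc1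
Why: Williamson ether synthesis in which K2CO3 deprotonates only the phenol, so the primary alcohol should stay free.

Step 5
Reactants: 8 2-[4-(benzyloxy)-3-methoxyphenyl]ethanol; 6 ethyl 3-[3-(benzyloxy)-4-methoxyphenyl]-2-(triphenylphosphoranylidene)propanoate
Product: 10 ethyl (E)-2-[3-(benzyloxy)-4-methoxybenzyl]-4-[4-(benzyloxy)-3-methoxyphenyl]but-2-enoate, via ring B arylacetaldehyde 9 (not isolated)
Conditions: Dess–Martin periodinane, pyridine, CH2Cl2, 0 °C to rt; then 6, rt to 40 °C; chromatography
Reagents that add atoms: none
Why: Dess–Martin oxidation should give the enolisable arylacetaldehyde under near-neutral conditions, and it is trapped in the same flask by Wittig olefination with the α-substituted stabilised ylide, which needs no added base and is expected to favour the E-enoate (ester trans to C7') as such ylides generally do.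

Step 6
Reactants: 10 ethyl (E)-2-[3-(benzyloxy)-4-methoxybenzyl]-4-[4-(benzyloxy)-3-methoxyphenyl]but-2-enoate
Product: 11 (E)-2-[3-(benzyloxy)-4-methoxybenzyl]-4-[4-(benzyloxy)-3-methoxyphenyl]but-2-en-1-ol
Conditions: i-Bu2AlH, CH2Cl2, −78 °C; aq. potassium sodium tartrate
Reagents that add atoms: none
Why: 1,2-Reduction of an α,β-unsaturated ester to the allylic alcohol with i-Bu2AlH at low temperature should leave the position and geometry of the alkene untouched.

Step 7
Reactants: 11 (E)-2-[3-(benzyloxy)-4-methoxybenzyl]-4-[4-(benzyloxy)-3-methoxyphenyl]but-2-en-1-ol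
Product: 12 (3R,4R)-3-[4-(benzyloxy)-3-methoxybenzyl]-4-[3-(benzyloxy)-4-methoxybenzyl]dihydrofuran-2(3H)-one
Conditions: Pd2(dba)3·CHCl3 (2 mol %), BICP (4.5 mol %, enantiomer giving the 3R,4R lactone), CO/H2 (1:1, ca. 55 bar), CH2Cl2, 80 °C
Reagents that add atoms: carbon monoxide [C-]#[O+]
Why: Proposed new method: a palladium hydride formed from zerovalent palladium, the bisphosphine and H2 is held by the C9 hydroxyl and adds syn across C8=C8' (H to the substituted C8, Pd to the less hindered C8'), CO inserts into the C8'–Pd bond with retention, and the tethered oxygen attacks the acylpalladium, so the γ-lactone closes by 5-exo-trig acyl–oxygen bond formation and the hydride is returned. The closest known reaction type is the Pd/BICP-catalysed asymmetric cyclocarbonylation of (E)-β,γ-disubstituted allylic alcohols that carry a γ-aryl group and a tertiary carbinol, which gives trans-α,β-disubstituted γ-butyrolactones; new here are the primary carbinol and a γ-benzyl alkene that is not conjugated to a ring. Syn addition to the E-alkene, in which C9 and C7' are trans, places the two arylmethyl groups trans on the ring, so the relative configuration of C8 and C8' follows from the alkene geometry and the absolute configuration of both from the alkene face that the chiral ligand selects. The step needs the acyl group at C8' (secured by the preference for the five-membered over the four-membered lactone and by palladium going to the less substituted carbon) and it needs carbonylation to outrun β-hydride elimination towards C7', which would move the alkene into conjugation with ring B; the hydroxyl tether and a high CO pressure are relied on for that.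

Step 8
Reactants: 12 (3R,4R)-3-[4-(benzyloxy)-3-methoxybenzyl]-4-[3-(benzyloxy)-4-methoxybenzyl]dihydrofuran-2(3H)-one
Product: 13 (2R,3R)-2-[3-(benzyloxy)-4-methoxybenzyl]-3-[4-(benzyloxy)-3-methoxybenzyl]butane-1,4-diol
Conditions: LiAlH4, THF, 0 °C to rt
Reagents that add atoms: none
Why: Hydride reduction of a lactone to the 1,4-diol, in which the carbonyl should be reduced faster than C8' can be enolised and the trans lactone is in any case the more stable epimer, so neither stereocentre is disturbed.

Step 9
Reactants: 13 (2R,3R)-2-[3-(benzyloxy)-4-methoxybenzyl]-3-[4-(benzyloxy)-3-methoxybenzyl]butane-1,4-diol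
Product: 14 (2R,3R)-2-[3-(benzyloxy)-4-methoxybenzyl]-3-[4-(benzyloxy)-3-methoxybenzyl]butane-1,4-diyl dibenzoate
Conditions: BzCl, pyridine, DMAP (cat.), CH2Cl2, 0 °C to rt
Reagents that add atoms: benzoyl chloride O=C(Cl)c1ccccc1
Why: DMAP-catalysed acylation of both primary alcohols with an acid chloride (esterification), with the phenols still masked as benzyl ethers so that only the two CH2OH groups react.

Step 10
Reactants: 14 (2R,3R)-2-[3-(benzyloxy)-4-methoxybenzyl]-3-[4-(benzyloxy)-3-methoxybenzyl]butane-1,4-diyl dibenzoate
Product: 15 (2R,3R)-2-(3-hydroxy-4-methoxybenzyl)-3-(4-hydroxy-3-methoxybenzyl)butane-1,4-diyl dibenzoate (CNP0306197.1)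
Conditions: H2 (1 atm), 10% Pd/C, EtOAc–EtOH, rt
Reagents that add atoms: none
Why: Hydrogenolysis of the two aryl benzyl ethers over Pd/C should free both phenols, while the benzoates sit on non-benzylic CH2–O bonds and survive and no stereocentre is touched.

**Compound list**

1 | 3-(benzyloxy)-4-methoxybenzaldehyde | COc1ccc(C=O)cc1OCc1ccccc1 | starting material
2 | [3-(benzyloxy)-4-methoxyphenyl]methanol | COc1ccc(CO)cc1OCc1ccccc1 | intermediate
3 | 3-(benzyloxy)-4-methoxybenzyl bromide | COc1ccc(CBr)cc1OCc1ccccc1 | intermediate
4 | ethyl (triphenylphosphoranylidene)acetate | CCOC(=O)C=P(c1ccccc1)(c1ccccc1)c1ccccc1 | starting material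
5 | {3-[3-(benzyloxy)-4-methoxyphenyl]-1-ethoxy-1-oxopropan-2-yl}triphenylphosphonium bromide | CCOC(=O)C(Cc1ccc(OC)c(OCc2ccccc2)c1)[P+](c1ccccc1)(c1ccccc1)c1ccccc1.[Br-] | intermediate
6 | ethyl 3-[3-(benzyloxy)-4-methoxyphenyl]-2-(triphenylphosphoranylidene)propanoate | CCOC(=O)C(Cc1ccc(OC)c(OCc2ccccc2)c1)=P(c1ccccc1)(c1ccccc1)c1ccccc1 | intermediate
7 | 2-(4-hydroxy-3-methoxyphenyl)ethanol | COc1cc(CCO)ccc1O | starting material
8 | 2-[4-(benzyloxy)-3-methoxyphenyl]ethanol | COc1cc(CCO)ccc1OCc1ccccc1 | intermediate
9 | 2-[4-(benzyloxy)-3-methoxyphenyl]acetaldehyde | COc1cc(CC=O)ccc1OCc1ccccc1 | intermediate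
10 | ethyl (E)-2-[3-(benzyloxy)-4-methoxybenzyl]-4-[4-(benzyloxy)-3-methoxyphenyl]but-2-enoate | CCOC(=O)/C(Cc1ccc(OC)c(OCc2ccccc2)c1)=C/Cc1ccc(OCc2ccccc2)c(OC)c1 | intermediate
11 | (E)-2-[3-(benzyloxy)-4-methoxybenzyl]-4-[4-(benzyloxy)-3-methoxyphenyl]but-2-en-1-ol | OC/C(Cc1ccc(OC)c(OCc2ccccc2)c1)=C/Cc1ccc(OCc2ccccc2)c(OC)c1 | intermediate
12 | (3R,4R)-3-[4-(benzyloxy)-3-methoxybenzyl]-4-[3-(benzyloxy)-4-methoxybenzyl]dihydrofuran-2(3H)-one | COc1ccc(C[C@H]2COC(=O)[C@@H]2Cc2ccc(OCc3ccccc3)c(OC)c2)cc1OCc1ccccc1 | intermediate
13 | (2R,3R)-2-[3-(benzyloxy)-4-methoxybenzyl]-3-[4-(benzyloxy)-3-methoxybenzyl]butane-1,4-diol | COc1ccc(C[C@@H](CO)[C@H](CO)Cc2ccc(OCc3ccccc3)c(OC)c2)cc1OCc1ccccc1 | intermediate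
14 | (2R,3R)-2-[3-(benzyloxy)-4-methoxybenzyl]-3-[4-(benzyloxy)-3-methoxybenzyl]butane-1,4-diyl dibenzoate | COc1ccc(C[C@@H](COC(=O)c2ccccc2)[C@H](COC(=O)c2ccccc2)Cc2ccc(OCc3ccccc3)c(OC)c2)cc1OCc1ccccc1 | intermediate
15 | (2R,3R)-2-(3-hydroxy-4-methoxybenzyl)-3-(4-hydroxy-3-methoxybenzyl)butane-1,4-diyl dibenzoate | COc1ccc(C[C@@H](COC(=O)c2ccccc2)[C@H](COC(=O)c2ccccc2)Cc2ccc(O)c(OC)c2)cc1O | target

**Step count**

Total steps: 10. Longest linear sequence: 9 steps (1, 2, 3, 5, 6, 7, 8, 9, 10, from compound 1); the ring B branch (step 4) joins at step 5.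

**Steps most likely to fail**

Step 7 (Proposed new method). The precedented substrates have a γ-aryl alkene and a tertiary carbinol; here the alkene is unconjugated and the carbinol primary. The step may therefore fail in several ways: migration of the alkene by the palladium hydride towards C7' before CO is taken up, redox isomerisation or ionisation of the primary allylic alcohol, or weak face discrimination. In that case the two stereocentres are set one after the other by known lignan chemistry. The fallback sets out from aldehyde 1 and comes back to the route at lactone 12. Stobbe condensation of 1 with dimethyl succinate (NaOMe, MeOH, reflux) should give the half-ester (E)-4-[3-(benzyloxy)-4-methoxyphenyl]-3-(methoxycarbonyl)but-3-enoic acid F1. Asymmetric hydrogenation with a cationic rhodium bisphosphine catalyst ([Rh(cod)2]BF4, MOD-DIOP in the antipode that gives the R acid, H2, MeOH, Et3N) sets C8 in (R)-4-[3-(benzyloxy)-4-methoxyphenyl]-3-(methoxycarbonyl)butanoic acid F2. Reduction of the ester in the presence of the carboxylate (KOH, then Ca(BH4)2 from CaCl2 and NaBH4, EtOH; acidic work-up) and lactonisation give (R)-4-[3-(benzyloxy)-4-methoxybenzyl]dihydrofuran-2(3H)-one F3. The lithium enolate of F3 (LiN(SiMe3)2, THF, −78 °C) is then alkylated anti to the C4 substituent by 4-(benzyloxy)-3-methoxybenzyl bromide F4 (made from commercial 4-(benzyloxy)-3-methoxybenzyl alcohol with PBr3), which sets C8' trans and gives 12.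

Step 5. The one-pot oxidation–olefination may suffer from self-condensation of the enolisable aldehyde, from incomplete E-selectivity of the hindered ylide, or from migration of the new alkene towards ring B. In that case the C8=C8' bond is made by olefin cross-metathesis instead of carbonyl olefination. The fallback sets out from ylide 6 and comes back at enoate 10. Ylide 6 and paraformaldehyde (THF, reflux) give ethyl 2-[3-(benzyloxy)-4-methoxybenzyl]acrylate F5. F5 then undergoes cross-metathesis with 4-allyl-1-(benzyloxy)-2-methoxybenzene F6 (from eugenol, benzyl bromide and K2CO3) under the second-generation Hoveyda–Grubbs catalyst RuCl2(H2IMes)(=CH-C6H4-2-OiPr) in toluene at 60–80 °C. 1,4-Benzoquinone is added to suppress ruthenium hydride isomerisation of the allylarene. As with methacrylate- and itaconate-type partners, the thermodynamically preferred E-trisubstituted enoate 10 is expected.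

Step 3. C-Alkylation of the stabilised ylide may stop short or be blurred by transylidation between alkylated and unalkylated phosphorus species, and the phosphonium salt may be partly hydrolysed during the base treatment, so that a mixture of ylides would reach step 5. In that case the phosphorus reagent is changed to a phosphonate carbanion. The fallback sets out from bromide 3 and comes back at enoate 10. The sodium salt of triethyl phosphonoacetate (NaH, THF, 0 °C) is alkylated by 3 to ethyl 3-[3-(benzyloxy)-4-methoxyphenyl]-2-(diethoxyphosphoryl)propanoate F7. Horner–Wadsworth–Emmons olefination of F7 with aldehyde 9 (made from 8 with Dess–Martin periodinane and used at once) under Masamune–Roush conditions (LiCl, DBU, MeCN, 0 °C) gives 10 after chromatographic removal of the Z isomer.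

**Further compounds**

F1 | step 7 | (E)-4-[3-(benzyloxy)-4-methoxyphenyl]-3-(methoxycarbonyl)but-3-enoic acid | COC(=O)/C(CC(=O)O)=C/c1ccc(OC)c(OCc2ccccc2)c1
F2 | step 7 | (R)-4-[3-(benzyloxy)-4-methoxyphenyl]-3-(methoxycarbonyl)butanoic acid | COC(=O)[C@@H](CC(=O)O)Cc1ccc(OC)c(OCc2ccccc2)c1
F3 | step 7 | (R)-4-[3-(benzyloxy)-4-methoxybenzyl]dihydrofuran-2(3H)-one | COc1ccc(C[C@H]2COC(=O)C2)cc1OCc1ccccc1
F4 | step 7 | 4-(benzyloxy)-3-methoxybenzyl bromide | COc1cc(CBr)ccc1OCc1ccccc1
F5 | step 5 | ethyl 2-[3-(benzyloxy)-4-methoxybenzyl]acrylate | C=C(Cc1ccc(OC)c(OCc2ccccc2)c1)C(=O)OCC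
F6 | step 5 | 4-allyl-1-(benzyloxy)-2-methoxybenzene | C=CCc1ccc(OCc2ccccc2)c(OC)c1
F7 | step 3 | ethyl 3-[3-(benzyloxy)-4-methoxyphenyl]-2-(diethoxyphosphoryl)propanoate | CCOC(=O)C(Cc1ccc(OC)c(OCc2ccccc2)c1)P(=O)(OCC)OCC
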